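The constants set the order of events: free base binds acid more strongly than the nucleophile does, 27000 M⁻¹ against 1800 M⁻¹, so free base frees the nucleophile and then takes up the acid set free in the coupling, whose balance stands at 0.33.

electrophile 1.5 M; protonated nucleophile 1.42 M; time 4.0 d

    nucleophile + acid set free ⇌ protonated nucleophile, settled at all times (K1 = 1800 M⁻¹)
    electrophile + acid set free → side product B (k2 = 0.083 M⁻¹ h⁻¹)
    electrophile + nucleophile ⇌ acid set free + target (K3 = 0.33, k3 = 0.54 M⁻¹ h⁻¹)
    acid set free + free base ⇌ salt of the base, settled at all times (K4 = 27000 M⁻¹)
    electrophile + target → side product A (k5 = 0.016 M⁻¹ h⁻¹)

- a species is counted by the electrophile in it: one side product A counts as two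
- the amount of free base is what is sought; it is there from the start
- run time (flask): 4.0 d

- the concentration of free base at which the part of the electrophile that has reacted at 4.0 d is just 90%, in M

Two extreme flasks can be solved in the head, both reckoned here with side product B set aside. The electrophile to be used is 1.35 M. If each electrophile used became target, each would cost two free base, one for the proton of its nucleophile and one for the acid set free, so 2.70 M is needed. If each target took a second electrophile into side product A, that pair would cost two free base, one per electrophile, so 1.35 M is enough. The real flask lies between them: the rate constant of coupling stands above that of the step to side product A, so target forms first and part of it goes on. This reckoning commits to the mean of the two, 2.03 M.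

That base pays for 1.01 M of target and leaves 0.487 M of electrophile for the step to side product A. With target replaced by its mean, 0.844 M, this tail is pseudo-first-order. It is reckoned with the tail dose D, the rate constant of side product A times the run time, 1.54 M⁻¹. Electrophile falls by exp(−D × mean target), to 0.133 M, which makes 91.1% used, close to the part wanted.

The forecast gives 2.1 M, a little above this reckoning: “the coupling stalls near equilibrium once the base runs out”.

The flask gives 2.04 M, and the forecast stands within its margin. Electrophile has a half-life of 0.077 d by the forward rate of coupling alone at 0.0330 d, but 2.8 d by the step to side product A at 4.00 d. Through D, that late half-life reads as 0.647 M of target. In the flask with a quarter more free base, 2.55 M, the same estimate puts 0.223 M of electrophile into the tail, and D with mean target 1.17 M gives 97.5% used; that run reads 96.2%.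

Its constants were set for the occasion; what happens was integrated by code.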